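**Retrosynthetic overview**
1. The strategy rests on the C8 carbinol, wedged between the quaternary C9 of ring B and C7 of ring D, and on the trans C6-methyl/C7-H pair of ring D. A C7 alkenyl nucleophile adding to a C8 aldehyde makes the C7–C8 bond and leaves a C6=C7 olefin for hydroxyl-directed hydrogenation.
2. Target ⇐ diene diol (directed hydrogenation of C6=C7) ⇐ C2 dienyl triflate + Me2CuLi (C2=C3 olefin made inside ring C) ⇐ tetracyclic C2 ketone / C8 allylic alcohol.
3. Tetracycle ⇐ intramolecular Nozaki–Hiyama–Kishi closure of ring C at C7–C8 ⇐ seco C8 aldehyde / C2 ketone carrying the ring-D alkenyl iodide.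
4. Seco compound ⇐ C20–C2 bond (organocerium + aldehyde) ⇐ trans-decalin C20 iodide (from 3,3-dimethylcyclohexanone and methyl vinyl ketone) + ring-D iodo-aldehyde (from (R)-4-silyloxycyclopentenone).
5. Ring order: A (given), B (Robinson annulation), D (given), C last.

Key step: step 23

Remark: atoms are numbered C1–C20 along the carbon backbone of the target (C2=C3 olefin, C5 and C8 carbinols, C9 and C12 quaternary; rings A and B cyclohexanes, C cyclooctene, D cyclopentane).
Remark: C3 is drawn cis to the C5 silyloxy group, but it is epimerisable once C2 is a carbonyl and is erased in step 25, so its configuration does not bear on the target.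
Remark: 3,3-dimethylcyclohexanone, (R)-1-phenylethylamine and (R)-4-(tert-butyldimethylsilyloxy)cyclopent-2-en-1-one are taken as commercial.

**Rings A/B fragment**

Step 1
Reactants: 1 3,3-dimethylcyclohexanone
Product: 3 2,5,5-trimethylcyclohexanone (racemic), via lithium enolate 2 (not isolated)
Conditions: LiN(i-Pr)2, THF, −78 °C; MeI, −78 → 0 °C
Reagents that add atoms: iodomethane, CI
Why: Kinetic enolate alkylation; deprotonation takes the methylene remote from the gem-dimethyl carbon and not the neopentyl one, so the methyl lands on the future C12 (racemic here, resolved dynamically in step 3).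

Step 2
Reactants: 3 2,5,5-trimethylcyclohexanone
Product: 4 N-[(R)-1-phenylethyl]imine of 3
Conditions: (R)-1-phenylethylamine, p-TsOH (cat.), toluene, reflux, Dean–Stark
Reagents that add atoms: (R)-1-phenylethylamine, C[C@@H](N)c1ccccc1
Why: Imine condensation with azeotropic removal of water; the imine equilibrates with its secondary enamines, which makes the future C12 stereochemically mobile.

Step 3
Reactants: 4 N-[(R)-1-phenylethyl]imine of 3; 5 methyl vinyl ketone
Product: 7 (S)-2,5,5-trimethyl-2-(3-oxobutyl)cyclohexanone, via Michael adduct imine 6 (not isolated)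
Conditions: THF, rt; then 10% aq. AcOH, rt
Reagents that add atoms: water, O
Why: Auxiliary-controlled Michael addition of the more substituted secondary enamine; the (R)-1-phenylethyl group shields one face so that quaternary C12 should form as the S isomer (the mirror image of the known course with the (S)-amine and 2-methylcyclohexanone), and any minor enantiomer becomes a separable diastereomer after union with the enantiopure ring-D fragment.

Step 4
Reactants: 7 (S)-2,5,5-trimethyl-2-(3-oxobutyl)cyclohexanone
Product: 9 (S)-4a,7,7-trimethyl-4,4a,5,6,7,8-hexahydronaphthalen-2(3H)-one, via aldol 8 (not isolated)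
Conditions: NaOMe, MeOH, 60 °C
Reagents that add atoms: none
Why: Intramolecular aldol condensation (second half of the Robinson annulation) closes ring B between C17 and C18; C12 is quaternary and cannot epimerise.

Step 5
Reactants: 9 (S)-4a,7,7-trimethyl-4,4a,5,6,7,8-hexahydronaphthalen-2(3H)-one
Product: 11 trans-fused C9 decalone with equatorial C18 allyl group, via lithium enolate 10 (not isolated)
Conditions: Li, NH3(l), THF, t-BuOH (1 equiv), −78 °C; then allyl bromide, −78 → −33 °C
Reagents that add atoms: allyl bromide, C=CCBr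
Why: Reductive alkylation; dissolving-metal reduction protonates C17 axially, anti to the C12 methyl (trans ring fusion), and the regiodefined enolate is allylated at C18, where the allyl group takes the equatorial (also thermodynamic) position.

Step 6
Reactants: 11 trans-fused C9 decalone with equatorial C18 allyl group
Product: 12 C9 nitrile (both C9 epimers)
Conditions: TosMIC, KOt-Bu, DME/EtOH, 0 → 40 °C
Reagents that add atoms: p-toluenesulfonylmethyl isocyanide, Cc1ccc(cc1)S(=O)(=O)C[N+]#[C-]
Why: Van Leusen reductive cyanation turns the ketone into the one-carbon-extended nitrile; the basic medium keeps the C18 allyl equatorial, and the C9 configuration is irrelevant because C9 is deprotonated next.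

Step 7
Reactants: 12 C9 nitrile (both C9 epimers)
Product: 14 C9 quaternary nitrile (cyano axial; benzyloxymethyl equatorial), via N-lithiated nitrile 13 (not isolated)
Conditions: LiN(i-Pr)2, THF, −78 °C; BnOCH2Cl, −78 → 0 °C
Reagents that add atoms: benzyl chloromethyl ether, ClCOCc1ccccc1
Why: Alkylation of the planar lithiated nitrile; the electrophile is expected to enter along the equatorial direction (no 1,3-diaxial contact with the axial hydrogens on C11 and C17), so C8 becomes equatorial and the cyano group, the future C9 methyl, axial.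

Step 8
Reactants: 14 C9 quaternary nitrile (cyano axial; benzyloxymethyl equatorial)
Product: 16 C9 axial aldehyde, via N-aluminio aldimine 15 (not isolated)
Conditions: i-Bu2AlH, toluene, −78 → 0 °C; then 1 M HCl, THF, 0 °C
Reagents that add atoms: water, O
Why: Partial reduction of the nitrile to the aluminium aldimine and hydrolysis; the aldehyde has no α-hydrogen, so C9 cannot epimerise.

Step 9
Reactants: 16 C9 axial aldehyde
Product: 18 C9-methyl decalin with C8 benzyl ether, via hydrazone 17 (not isolated)
Conditions: N2H4·H2O, diethylene glycol, 130 °C; then KOH, 200 °C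
Reagents that add atoms: none
Why: Wolff–Kishner reduction turns the hindered aldehyde into the axial C9 methyl; the benzyl ether and the isolated terminal olefin are inert to hydrazine and hot KOH.

Step 10
Reactants: 18 C9-methyl decalin with C8 benzyl ether
Product: 19 C8 primary alcohol
Conditions: Li, NH3(l), THF, −78 °C; then NH4Cl
Reagents that add atoms: none
Why: Dissolving-metal cleavage of the benzyl ether, which leaves the monosubstituted olefin alone; this frees C8–OH for a group that can later be removed beside an alkenyl iodide.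

Step 11
Reactants: 19 C8 primary alcohol
Product: 20 C8 triethylsilyl ether
Conditions: Et3SiCl, imidazole, DMF, rt
Reagents that add atoms: chlorotriethylsilane, CC[Si](Cl)(CC)CC
Why: Silylation of the neopentyl primary alcohol; the triethylsilyl ether survives ozonolysis, iodination and organolithium chemistry and is later cleaved beside the C5 tert-butyldimethylsilyl ether.

Step 12
Reactants: 20 C8 triethylsilyl ether
Product: 22 C20 primary alcohol, via ozonide 21 (not isolated)
Conditions: O3, CH2Cl2, −78 °C; then NaBH4, MeOH, −78 → 0 °C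
Reagents that add atoms: ozone, [O-][O+]=O
Why: Ozonolysis of the only olefin with reductive work-up shortens the allyl group to the two-carbon C19–C20 arm.

Step 13
Reactants: 22 C20 primary alcohol
Product: 23 C20 primary iodide
Conditions: I2, PPh3, imidazole, CH2Cl2, 0 °C
Reagents that add atoms: iodine, [I][I]
Why: Appel-type iodination of the unhindered primary alcohol; no stereocentre is touched.

**Ring D fragment**

Step 14
Reactants: 24 (R)-4-(tert-butyldimethylsilyloxy)cyclopent-2-en-1-one
Product: 25 (3R,4R)-4-(tert-butyldimethylsilyloxy)-3-methyl-1-(trimethylsilyloxy)cyclopent-1-ene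
Conditions: Me2CuLi (from MeLi, CuI), Me3SiCl, THF, −78 °C
Reagents that add atoms: lithium dimethylcuprate, [Li+].C[Cu-]C; chlorotrimethylsilane, C[Si](C)(C)Cl
Why: Cuprate conjugate addition anti to the silyloxy group with in situ O-silylation, which fixes the enol ether toward C7 and prevents enolate equilibration and loss of the silyloxy group; the temporary C6 centre is removed in step 15.

Step 15
Reactants: 25 (3R,4R)-4-(tert-butyldimethylsilyloxy)-3-methyl-1-(trimethylsilyloxy)cyclopent-1-ene
Product: 26 (R)-4-(tert-butyldimethylsilyloxy)-3-methylcyclopent-2-en-1-one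
Conditions: Pd(OAc)2 (1.05 equiv), MeCN, rt
Reagents that add atoms: none
Why: Saegusa–Ito oxidation of the silyl enol ether restores the enone, now carrying the C6 methyl; C5 is untouched.

Step 16
Reactants: 26 (R)-4-(tert-butyldimethylsilyloxy)-3-methylcyclopent-2-en-1-one
Product: 27 (R)-4-(tert-butyldimethylsilyloxy)-2-iodo-3-methylcyclopent-2-en-1-one
Conditions: I2, pyridine, CH2Cl2, 0 °C → rt
Reagents that add atoms: iodine, [I][I]
Why: Amine-mediated α-iodination of the enone (addition–elimination) places iodine on C7 only.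

Step 17
Reactants: 27 (R)-4-(tert-butyldimethylsilyloxy)-2-iodo-3-methylcyclopent-2-en-1-one
Product: 28 (R)-1-(tert-butyldimethylsilyloxy)-3-iodo-2-methyl-4-methylenecyclopent-2-ene
Conditions: Ph3PCH3Br, KOt-Bu, THF, 0 °C; then 27, 0 °C → rt
Reagents that add atoms: methylenetriphenylphosphorane, C=P(c1ccccc1)(c1ccccc1)c1ccccc1
Why: Wittig methylenation of the ketone introduces C2 as an exocyclic methylene on C3; loss of the silyloxy group from any enolate is blocked because it would give a cyclopentadienone.

Step 18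
Reactants: 28 (R)-1-(tert-butyldimethylsilyloxy)-3-iodo-2-methyl-4-methylenecyclopent-2-ene
Product: 30 [(1R,4R)-4-(tert-butyldimethylsilyloxy)-2-iodo-3-methylcyclopent-2-en-1-yl]methanol, via alkylborane 29 (not isolated)
Conditions: 9-BBN, THF, 0 °C → rt; then NaOH, H2O2, 0 °C
Reagents that add atoms: hydrogen peroxide, OO
Why: Anti-Markovnikov hydroboration–oxidation of the exocyclic 1,1-disubstituted olefin (the tetrasubstituted iodo-olefin is too hindered for 9-BBN); the borane should approach anti to the silyloxy group, giving C3 cis to it, a centre that is erased later.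

Step 19
Reactants: 30 [(1R,4R)-4-(tert-butyldimethylsilyloxy)-2-iodo-3-methylcyclopent-2-en-1-yl]methanol
Product: 31 (1R,4R)-4-(tert-butyldimethylsilyloxy)-2-iodo-3-methylcyclopent-2-ene-1-carbaldehyde
Conditions: Dess–Martin periodinane, NaHCO3, CH2Cl2, 0 °C
Reagents that add atoms: none
Why: Buffered Dess–Martin oxidation gives the β,γ-unsaturated aldehyde without acid or base strong enough to move the olefin into conjugation; it is used at once.

**Fragment union and ring C**

Step 20
Reactants: 23 C20 primary iodide; 31 (1R,4R)-4-(tert-butyldimethylsilyloxy)-2-iodo-3-methylcyclopent-2-ene-1-carbaldehyde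
Product: 34 seco C2 secondary alcohol (both C2 epimers), via alkyllithium 32 (not isolated), via organocerium 33 (not isolated)
Conditions: 23, t-BuLi (2.1 equiv), Et2O, −78 °C; CeCl3, THF, −78 °C; then 31, −78 °C; aq. NH4Cl
Reagents that add atoms: none
Why: Iodine–lithium exchange, transmetalation to cerium and 1,2-addition to the aldehyde; the organocerium reagent is weakly basic and does not exchange with the alkenyl iodide, so the enolisable aldehyde and the C7–I bond survive, and the C2 epimers converge in step 22.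

Step 21
Reactants: 34 seco C2 secondary alcohol (both C2 epimers)
Product: 35 seco C2,C8-diol
Conditions: PPTS, MeOH/CH2Cl2, 0 °C
Reagents that add atoms: none
Why: Acid-catalysed methanolysis removes the primary triethylsilyl ether much faster than the secondary tert-butyldimethylsilyl ether, and no ketone is yet present that could isomerise.

Step 22
Reactants: 35 seco C2,C8-diol
Product: 36 seco C8 aldehyde / C2 ketone with ring-D alkenyl iodide
Conditions: Dess–Martin periodinane (3 equiv), NaHCO3, CH2Cl2, 0 °C → rt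
Reagents that add atoms: none
Why: Double Dess–Martin oxidation gives the C2 ketone and the C8 aldehyde in one neutral operation, which spares the acidic C3–H of the β,γ-unsaturated ketone.

Step 23
Reactants: 36 seco C8 aldehyde / C2 ketone with ring-D alkenyl iodide
Product: 38 tetracyclic C8 allylic alcohol with C2 ketone and C6=C7 olefin, via alkenylchromium 37 (not isolated)
Conditions: CrCl2 (10 equiv), NiCl2 (0.1 equiv), degassed DMSO/THF, rt, 0.002 M, slow addition of 36
Reagents that add atoms: none
Why: Zerovalent nickel, formed from NiCl2 by CrCl2, inserts into the C7–I bond, the alkenyl group passes to trivalent chromium, and alkenylchromium 37 adds to the C8 aldehyde; this is the intramolecular Nozaki–Hiyama–Kishi reaction, whose closest known use is the closure of medium rings from alkenyl iodides and α-quaternary aldehydes. Ring C closes in the 8-exo-trig mode, forming the C7–C8 bond. C8 is the one new stereocentre and is under substrate control: with the two arms trans-diequatorial on the chair of ring B, the transition state is expected to turn the chromium-bound oxygen away from the axial C9 methyl, so that the C8–O bond ends up anti to that methyl as in the target; this sense is a prediction and the main uncertainty. The step needs aldehyde-over-ketone chemoselectivity, which is intrinsic to organochromium reagents, so the C2 ketone and its acidic C3–H are left alone. It also needs cyclisation to beat intermolecular coupling, which high dilution, the gauche disposition of the arms on ring B and the rigid ring-D unit in the tether should secure.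

**Endgame**

Step 24
Reactants: 38 tetracyclic C8 allylic alcohol with C2 ketone and C6=C7 olefin
Product: 39 C8 triethylsilyl ether of 38
Conditions: Et3SiOTf, 2,6-lutidine, CH2Cl2, −78 → 0 °C
Reagents that add atoms: triethylsilyl trifluoromethanesulfonate, CC[Si](CC)(CC)OS(=O)(=O)C(F)(F)F
Why: Silylation of the hindered allylic alcohol with the silyl triflate, so that the base and triflating agent of step 25 meet only the ketone.

Step 25
Reactants: 39 C8 triethylsilyl ether of 38
Product: 41 C2 dienyl triflate (C2=C3 and C6=C7), via potassium dienolate 40 (not isolated)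
Conditions: KN(SiMe3)2 (1.05 equiv), THF, −78 → −40 °C; PhNTf2, −78 → 0 °C; aq. NH4Cl
Reagents that add atoms: N-phenylbis(trifluoromethanesulfonimide), O=S(=O)(N(c1ccccc1)S(=O)(=O)C(F)(F)F)C(F)(F)F
Why: Enol triflate formation; C3–H is activated by both the carbonyl and the C6=C7 olefin, so the extended dienolate toward C3 forms in preference to the C20 enolate, and the ring fixes the C2=C3 geometry (this erases C3).

Step 26
Reactants: 41 C2 dienyl triflate (C2=C3 and C6=C7)
Product: 42 bis-silyl diene with C1 methyl on C2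
Conditions: Me2CuLi (from MeLi, CuI), THF, −20 → 0 °C
Reagents that add atoms: lithium dimethylcuprate, [Li+].C[Cu-]C
Why: Cuprate coupling of the enol triflate replaces the triflate by methyl with retention of the ring-fixed olefin geometry, giving the tetrasubstituted C2=C3 olefin.

Step 27
Reactants: 42 bis-silyl diene with C1 methyl on C2
Product: 43 diene diol (C5–OH and C8–OH free)
Conditions: Bu4NF, THF, rt
Reagents that add atoms: none
Why: Fluoride removes both silyl ethers under non-acidic conditions, which spares the ionisable dienylic alcohols.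

Step 28
Reactants: 43 diene diol (C5–OH and C8–OH free)
Product: 44 target CNP0213887.1
Conditions: [Ir(cod)(PCy3)(py)]PF6 (10 mol %), H2 (1 atm), CH2Cl2, rt, stopped after one equivalent of H2
Reagents that add atoms: none
Why: Hydroxyl-directed hydrogenation; the C5 and C8 hydroxyls lie on the same face and deliver H2 to C6=C7 from that face, which sets C6 (methyl trans to C5–OH) and C7 (H cis to C8–OH), while C2=C3 is only homoallylic to the hydroxyls and the s-trans diene cannot chelate the metal.

**Compound list**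
1 | 3,3-dimethylcyclohexanone | CC1(C)CCCC(=O)C1 | starting material
2 | lithium enolate of 1 (toward the methylene remote from the gem-dimethyl carbon) | [Li]OC1=CCCC(C)(C)C1 | intermediate (not isolated)
3 | 2,5,5-trimethylcyclohexanone (racemic) | CC1CCC(C)(C)CC1=O | intermediate
4 | N-[(R)-1-phenylethyl]imine of 3 | CC1CCC(C)(C)CC1=N[C@H](C)c1ccccc1 | intermediate
5 | methyl vinyl ketone | CC(=O)C=C | starting material
6 | Michael adduct imine (C12 S) | CC(=O)CC[C@]1(C)CCC(C)(C)CC1=N[C@H](C)c1ccccc1 | intermediate (not isolated)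
7 | (S)-2,5,5-trimethyl-2-(3-oxobutyl)cyclohexanone | CC(=O)CC[C@]1(C)CCC(C)(C)CC1=O | intermediate
8 | bicyclic aldol (C17 carbinol, C9 ketone) | O=C1CC[C@]2(C)CCC(C)(C)CC2(O)C1 | intermediate (not isolated)
9 | (S)-4a,7,7-trimethyl-4,4a,5,6,7,8-hexahydronaphthalen-2(3H)-one (C9 ketone, C17=C18) | O=C1CC[C@]2(C)CCC(C)(C)CC2=C1 | intermediate
10 | lithium enolate (C9–OLi, C9=C18, trans ring fusion) | [Li]OC1=C[C@@H]2CC(C)(C)CC[C@@]2(C)CC1 | intermediate (not isolated)
11 | trans-fused C9 decalone with equatorial C18 allyl group (allyl trans to C12 methyl) | O=C1CC[C@]2(C)CCC(C)(C)C[C@H]2[C@@H]1CC=C | intermediate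
12 | C9 nitrile (both C9 epimers) | N#CC1CC[C@]2(C)CCC(C)(C)C[C@H]2[C@@H]1CC=C | intermediate
13 | N-lithiated nitrile (keteniminate) | [Li]N=C=C1CC[C@]2(C)CCC(C)(C)C[C@H]2[C@@H]1CC=C | intermediate (not isolated)
14 | C9 quaternary nitrile (cyano axial, benzyloxymethyl equatorial) | N#C[C@]1(COCc2ccccc2)CC[C@]2(C)CCC(C)(C)C[C@H]2[C@@H]1CC=C | intermediate
15 | N-(diisobutylaluminio) aldimine | CC(C)C[Al](CC(C)C)N=C[C@]1(COCc2ccccc2)CC[C@]2(C)CCC(C)(C)C[C@H]2[C@@H]1CC=C | intermediate (not isolated)
16 | C9 axial aldehyde (benzyloxymethyl equatorial) | O=C[C@]1(COCc2ccccc2)CC[C@]2(C)CCC(C)(C)C[C@H]2[C@@H]1CC=C | intermediate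
17 | hydrazone of 16 | NN=C[C@]1(COCc2ccccc2)CC[C@]2(C)CCC(C)(C)C[C@H]2[C@@H]1CC=C | intermediate (not isolated)
18 | C9-methyl decalin with C8 benzyl ether and C18 allyl | C[C@]1(COCc2ccccc2)CC[C@]2(C)CCC(C)(C)C[C@H]2[C@@H]1CC=C | intermediate
19 | C8 primary alcohol with C18 allyl | C[C@]1(CO)CC[C@]2(C)CCC(C)(C)C[C@H]2[C@@H]1CC=C | intermediate
20 | C8 triethylsilyl ether with C18 allyl | C[C@]1(CO[Si](CC)(CC)CC)CC[C@]2(C)CCC(C)(C)C[C@H]2[C@@H]1CC=C | intermediate
21 | ozonide of 20 | C[C@]1(CO[Si](CC)(CC)CC)CC[C@]2(C)CCC(C)(C)C[C@H]2[C@@H]1CC1OCOO1 | intermediate (not isolated)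
22 | C20 primary alcohol (C8 triethylsilyl ether) | C[C@]1(CO[Si](CC)(CC)CC)CC[C@]2(C)CCC(C)(C)C[C@H]2[C@@H]1CCO | intermediate
23 | C20 primary iodide (C8 triethylsilyl ether) | C[C@]1(CO[Si](CC)(CC)CC)CC[C@]2(C)CCC(C)(C)C[C@H]2[C@@H]1CCI | intermediate
24 | (R)-4-(tert-butyldimethylsilyloxy)cyclopent-2-en-1-one | O=C1C[C@@H](O[Si](C)(C)C(C)(C)C)C=C1 | starting material
25 | (3R,4R)-4-(tert-butyldimethylsilyloxy)-3-methyl-1-(trimethylsilyloxy)cyclopent-1-ene | C[Si](C)(C)OC1=C[C@@H](C)[C@H](O[Si](C)(C)C(C)(C)C)C1 | intermediate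
26 | (R)-4-(tert-butyldimethylsilyloxy)-3-methylcyclopent-2-en-1-one | O=C1C[C@@H](O[Si](C)(C)C(C)(C)C)C(C)=C1 | intermediate
27 | (R)-4-(tert-butyldimethylsilyloxy)-2-iodo-3-methylcyclopent-2-en-1-one | O=C1C[C@@H](O[Si](C)(C)C(C)(C)C)C(C)=C1I | intermediate
28 | (R)-1-(tert-butyldimethylsilyloxy)-3-iodo-2-methyl-4-methylenecyclopent-2-ene | C=C1C[C@@H](O[Si](C)(C)C(C)(C)C)C(C)=C1I | intermediate
29 | B-alkyl-9-borabicyclo[3.3.1]nonane from 28 | B1(C[C@H]2C[C@@H](O[Si](C)(C)C(C)(C)C)C(C)=C2I)C2CCCC1CCC2 | intermediate (not isolated)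
30 | [(1R,4R)-4-(tert-butyldimethylsilyloxy)-2-iodo-3-methylcyclopent-2-en-1-yl]methanol | OC[C@H]1C[C@@H](O[Si](C)(C)C(C)(C)C)C(C)=C1I | intermediate
31 | (1R,4R)-4-(tert-butyldimethylsilyloxy)-2-iodo-3-methylcyclopent-2-ene-1-carbaldehyde | O=C[C@H]1C[C@@H](O[Si](C)(C)C(C)(C)C)C(C)=C1I | intermediate
32 | C20 alkyllithium | C[C@]1(CO[Si](CC)(CC)CC)CC[C@]2(C)CCC(C)(C)C[C@H]2[C@@H]1CC[Li] | intermediate (not isolated)
33 | C20 organocerium dichloride | C[C@]1(CO[Si](CC)(CC)CC)CC[C@]2(C)CCC(C)(C)C[C@H]2[C@@H]1CC[Ce](Cl)Cl | intermediate (not isolated)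
34 | seco C2 secondary alcohol (both C2 epimers; C8 triethylsilyl ether, C5 tert-butyldimethylsilyl ether) | C[C@]1(CO[Si](CC)(CC)CC)CC[C@]2(C)CCC(C)(C)C[C@H]2[C@@H]1CCC(O)[C@H]1C[C@@H](O[Si](C)(C)C(C)(C)C)C(C)=C1I | intermediate
35 | seco C2,C8-diol | C[C@]1(CO)CC[C@]2(C)CCC(C)(C)C[C@H]2[C@@H]1CCC(O)[C@H]1C[C@@H](O[Si](C)(C)C(C)(C)C)C(C)=C1I | intermediate
36 | seco C8 aldehyde / C2 ketone with ring-D alkenyl iodide | O=C[C@@]1(C)CC[C@]2(C)CCC(C)(C)C[C@H]2[C@@H]1CCC(=O)[C@H]1C[C@@H](O[Si](C)(C)C(C)(C)C)C(C)=C1I | intermediate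
37 | C7 alkenylchromium dichloride | O=C[C@@]1(C)CC[C@]2(C)CCC(C)(C)C[C@H]2[C@@H]1CCC(=O)[C@H]1C[C@@H](O[Si](C)(C)C(C)(C)C)C(C)=C1[Cr](Cl)Cl | intermediate (not isolated)
38 | tetracyclic C8 allylic alcohol with C2 ketone and C6=C7 olefin | O=C1[C@H]2C[C@@H](O[Si](C)(C)C(C)(C)C)C(C)=C2[C@@H](O)[C@@]2(C)CC[C@]3(C)CCC(C)(C)C[C@H]3[C@@H]2CC1 | intermediate
39 | C8 triethylsilyl ether of 38 | O=C1[C@H]2C[C@@H](O[Si](C)(C)C(C)(C)C)C(C)=C2[C@@H](O[Si](CC)(CC)CC)[C@@]2(C)CC[C@]3(C)CCC(C)(C)C[C@H]3[C@@H]2CC1 | intermediate
40 | potassium dienolate (O–C2=C3–C7=C6) | [K]O/C1=C2\C[C@@H](O[Si](C)(C)C(C)(C)C)C(C)=C2[C@@H](O[Si](CC)(CC)CC)[C@@]2(C)CC[C@]3(C)CCC(C)(C)C[C@H]3[C@@H]2CC1 | intermediate (not isolated)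
41 | C2 dienyl triflate | O=S(=O)(O/C1=C2\C[C@@H](O[Si](C)(C)C(C)(C)C)C(C)=C2[C@@H](O[Si](CC)(CC)CC)[C@@]2(C)CC[C@]3(C)CCC(C)(C)C[C@H]3[C@@H]2CC1)C(F)(F)F | intermediate
42 | bis-silyl diene with C1 methyl on C2 | C/C1=C2\C[C@@H](O[Si](C)(C)C(C)(C)C)C(C)=C2[C@@H](O[Si](CC)(CC)CC)[C@@]2(C)CC[C@]3(C)CCC(C)(C)C[C@H]3[C@@H]2CC1 | intermediate
43 | diene diol | C/C1=C2\C[C@@H](O)C(C)=C2[C@@H](O)[C@@]2(C)CC[C@]3(C)CCC(C)(C)C[C@H]3[C@@H]2CC1 | intermediate
44 | CNP0213887.1 | C/C1=C2\C[C@@H](O)[C@H](C)[C@@H]2[C@@H](O)[C@@]2(C)CC[C@]3(C)CCC(C)(C)C[C@H]3[C@@H]2CC1 | target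

**Totals**
Total step count: 28. Longest linear sequence: 22 steps (steps 1–13, then 20–28).

**Steps most likely to fail**

Risk 1, step 23 (key step). The alkenylchromium may add to the other face of the aldehyde (poor or reversed facial selectivity at C8), or protodeiodination may outrun the slow 8-membered closure. Fallback: C8 is set by reagent-controlled reduction on a later, more rigid intermediate instead of by the ring closure. It sets out from 36: the cyclisation product of the wrong configuration, the C8 epimer of 38 F1, is silylated with Et3SiOTf to its triethylsilyl ether F2, converted with KN(SiMe3)2/PhNTf2 to the epimeric dienyl triflate F3, and methylated with Me2CuLi to the C8-epimeric bis-silyl diene F4. HF·pyridine/pyridine then removes the triethylsilyl group selectively to give the C8-epimeric mono-alcohol F5, Dess–Martin oxidation gives the C8 dienone F6, and Corey–Bakshi–Shibata reduction (oxazaborolidine enantiomer chosen to deliver hydride to the face syn to the C9 methyl) gives the C8 alcohol of target configuration F7. Bu4NF removes the C5 silyl group and the route is rejoined at 43.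

Risk 2, step 28. After C6=C7 is reduced the catalyst may go on to the C2=C3 olefin (over-reduction), or the acidic iridium hydride may ionise the dienylic alcohols. Fallback: hydrogenate before the diene exists. It sets out from 38: Bu4NF gives the desilylated keto-diol F8, and [Ir(cod)(PCy3)(py)]PF6/H2 reduces its only olefin under direction by both hydroxyls to the saturated keto-diol F9. Et3SiOTf/2,6-lutidine gives the bis(triethylsilyl) ether F10. Equilibration to the more substituted enolate toward C3 (KN(SiMe3)2 with a slight excess of ketone, then PhNTf2) gives the C2 enol triflate F11, Me2CuLi gives the bis(triethylsilyl) ether of the target F12, and Bu4NF returns to 44.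

Risk 3, step 7. Facial selectivity may be poor, with the electrophile entering on the axial rather than the equatorial face of the lithiated nitrile. Fallback: reverse the order in which the two C9 substituents are made, so that the face the electrophile is found to prefer receives the methyl. It sets out from 12: LiN(i-Pr)2/MeI gives the methylated nitrile with axial methyl and equatorial cyano group F13, i-Bu2AlH gives the C8 aldehyde F14, and NaBH4 reduces it to 19, where the route is rejoined.

**Further compounds**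
F1 | step 23 | C8 epimer of 38 | O=C1[C@H]2C[C@@H](O[Si](C)(C)C(C)(C)C)C(C)=C2[C@H](O)[C@@]2(C)CC[C@]3(C)CCC(C)(C)C[C@H]3[C@@H]2CC1
F2 | step 23 | triethylsilyl ether of F1 | O=C1[C@H]2C[C@@H](O[Si](C)(C)C(C)(C)C)C(C)=C2[C@H](O[Si](CC)(CC)CC)[C@@]2(C)CC[C@]3(C)CCC(C)(C)C[C@H]3[C@@H]2CC1
F3 | step 23 | C8-epimeric dienyl triflate | O=S(=O)(O/C1=C2\C[C@@H](O[Si](C)(C)C(C)(C)C)C(C)=C2[C@H](O[Si](CC)(CC)CC)[C@@]2(C)CC[C@]3(C)CCC(C)(C)C[C@H]3[C@@H]2CC1)C(F)(F)F
F4 | step 23 | C8-epimeric bis-silyl diene | C/C1=C2\C[C@@H](O[Si](C)(C)C(C)(C)C)C(C)=C2[C@H](O[Si](CC)(CC)CC)[C@@]2(C)CC[C@]3(C)CCC(C)(C)C[C@H]3[C@@H]2CC1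
F5 | step 23 | C8-epimeric mono-alcohol (C5 silyl ether kept) | C/C1=C2\C[C@@H](O[Si](C)(C)C(C)(C)C)C(C)=C2[C@H](O)[C@@]2(C)CC[C@]3(C)CCC(C)(C)C[C@H]3[C@@H]2CC1
F6 | step 23 | C8 dienone (C5 silyl ether kept) | C/C1=C2\C[C@@H](O[Si](C)(C)C(C)(C)C)C(C)=C2C(=O)[C@@]2(C)CC[C@]3(C)CCC(C)(C)C[C@H]3[C@@H]2CC1
F7 | step 23 | C8 alcohol of target configuration (C5 silyl ether kept) | C/C1=C2\C[C@@H](O[Si](C)(C)C(C)(C)C)C(C)=C2[C@@H](O)[C@@]2(C)CC[C@]3(C)CCC(C)(C)C[C@H]3[C@@H]2CC1
F8 | step 28 | desilylated keto-diol (C2 ketone, C6=C7 olefin) | O=C1[C@H]2C[C@@H](O)C(C)=C2[C@@H](O)[C@@]2(C)CC[C@]3(C)CCC(C)(C)C[C@H]3[C@@H]2CC1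
F9 | step 28 | saturated keto-diol (C6 and C7 as in the target, C3 unassigned) | O=C1C2C[C@@H](O)[C@H](C)[C@@H]2[C@@H](O)[C@@]2(C)CC[C@]3(C)CCC(C)(C)C[C@H]3[C@@H]2CC1
F10 | step 28 | bis(triethylsilyl) ether of F9 | O=C1C2C[C@@H](O[Si](CC)(CC)CC)[C@H](C)[C@@H]2[C@@H](O[Si](CC)(CC)CC)[C@@]2(C)CC[C@]3(C)CCC(C)(C)C[C@H]3[C@@H]2CC1
F11 | step 28 | C2 enol triflate (C2=C3) | O=S(=O)(O/C1=C2\C[C@@H](O[Si](CC)(CC)CC)[C@H](C)[C@@H]2[C@@H](O[Si](CC)(CC)CC)[C@@]2(C)CC[C@]3(C)CCC(C)(C)C[C@H]3[C@@H]2CC1)C(F)(F)F
F12 | step 28 | bis(triethylsilyl) ether of 44 | C/C1=C2\C[C@@H](O[Si](CC)(CC)CC)[C@H](C)[C@@H]2[C@@H](O[Si](CC)(CC)CC)[C@@]2(C)CC[C@]3(C)CCC(C)(C)C[C@H]3[C@@H]2CC1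
F13 | step 7 | methylated nitrile (methyl axial, cyano equatorial) | C[C@]1(C#N)CC[C@]2(C)CCC(C)(C)C[C@H]2[C@@H]1CC=C
F14 | step 7 | C8 aldehyde with C18 allyl | C[C@]1(C=O)CC[C@]2(C)CCC(C)(C)C[C@H]2[C@@H]1CC=C
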